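**Retrosynthetic overview**

1. Target 21 ⇐ bis-MOM flavanone 20 by acidic MOM removal; ring B is bought as resorcinol.
2. 20 ⇐ acyclic hydroxy enone keto ester 18 in one pot: ring C closes first (alcohol O onto the C-8a carbonyl, 1,3-carbonyl transposition, C2–O bond untouched), then ring A (C-4a onto the ester, Claisen, aromatisation).
3. 18 ⇐ dianion of the diprenylated β-keto ester 16 + (S)-lactone 12 (ring-opening acylation makes C8–C8a).
4. 12 ⇐ aldehyde 7 + Brassard's diene 10 by catalytic asymmetric hetero-Diels–Alder (sets the only stereocentre; the lactone ring is sacrificial); 16 ⇐ methyl acetoacetate + 2 prenyl bromide.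
5. 7 ⇐ resorcinol by MOM protection and two directed ortho-lithiations (prenyl, then CHO).

Assumption: the stereodescriptor of the SMILES is read as (2S) (natural flavanone series); C-2 is the only stereocentre, and flavanone numbering is used for ring atoms.

**Route**

Step 1
Reactants: 1 resorcinol
Product: 2 1,3-bis(methoxymethoxy)benzene
Conditions: MOMCl (2.5 equiv), K2CO3, acetone, 0 °C to rt
Reagents that add atoms: chloromethyl methyl ether (MOMCl), COCCl
Why: Williamson-type O-alkylation (MOM protection) of both phenols; the MOM ethers direct both later lithiations and survive every step up to the last.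

Step 2
Reactants: 2 1,3-bis(methoxymethoxy)benzene; 3 prenyl bromide (1-bromo-3-methylbut-2-ene)
Product: 5 1,3-bis(methoxymethoxy)-2-(3-methylbut-2-en-1-yl)benzene, via aryllithium 4 (not isolated)
Conditions: n-BuLi, THF, 0 °C to rt; CuI (10 mol%), 3, −78 °C to rt
Reagents that add atoms: none
Why: Directed ortho-metalation occurs at C-2, the site flanked and coordinated by both OMOM groups, and the aryllithium is allylated by prenyl bromide under CuI catalysis (SN2, no allylic transposition).

Step 3
Reactants: 5 1,3-bis(methoxymethoxy)-2-(3-methylbut-2-en-1-yl)benzene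
Product: 7 2,4-bis(methoxymethoxy)-3-(3-methylbut-2-en-1-yl)benzaldehyde, via aryllithium 6 (not isolated)
Conditions: n-BuLi, TMEDA, THF, 0 °C; DMF, 0 °C to rt; H2O
Reagents that add atoms: N,N-dimethylformamide (DMF), CN(C)C=O
Why: A second directed ortho-metalation at the position ortho to an OMOM group (C-4 and C-6 are equivalent), followed by formylation with DMF, gives the 1,2,3,4-substitution pattern of ring B.

Step 4
Reactants: 8 methyl (2E)-3-methoxybut-2-enoate
Product: 10 (1E)-1,3-dimethoxy-1-(trimethylsilyloxy)buta-1,3-diene (Brassard's diene), via lithium dienolate 9 (not isolated)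
Conditions: LiN(iPr)2, THF, −78 °C; TMSCl, −78 °C to rt; distil
Reagents that add atoms: chlorotrimethylsilane (TMSCl), C[Si](C)(C)Cl
Why: γ-Deprotonation of the vinylogous ester and O-silylation of the lithium dienolate (silyl ketene acetal formation) give the diene.

Step 5
Reactants: 7 2,4-bis(methoxymethoxy)-3-(3-methylbut-2-en-1-yl)benzaldehyde; 10 Brassard's diene (1.5 equiv)
Product: 12 (6S)-6-[2,4-bis(methoxymethoxy)-3-(3-methylbut-2-en-1-yl)phenyl]-4-methoxy-5,6-dihydro-2H-pyran-2-one, via silyl aldol adduct 11 (not isolated)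
Conditions: (S)-BINOL (20 mol%), Ti(OiPr)4 (20 mol%), 4 Å MS, THF, 0 °C to rt; then TFA (cat.), CH2Cl2, 0 °C
Reagents that add atoms: none
Why: Catalytic enantioselective hetero-Diels–Alder reaction (stepwise vinylogous Mukaiyama aldol, then lactonisation with loss of MeOSiMe3) in which the (S)-BINOL–Ti(OiPr)4 complex exposes the Si face of the bound aldehyde, setting the (S) centre that becomes C-2; the sense is assigned by analogy with BINOL–Ti additions to aldehydes and must be confirmed by HPLC and optical rotation.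

Step 6
Reactants: 13 methyl acetoacetate; 3 prenyl bromide (first equivalent)
Product: 16 methyl 7-methyl-2-(3-methylbut-2-en-1-yl)-3-oxooct-6-enoate, via dianion 14 (not isolated), via lithium enolate 15 (not isolated)
Conditions: LiN(iPr)2 (2.1 equiv), THF, 0 °C; 3 (1.0 equiv), 0 °C; then prenyl bromide (second portion, 1.1 equiv), DMPU, rt to 50 °C
Reagents that add atoms: prenyl bromide (second equivalent, 1-bromo-3-methylbut-2-ene), CC(C)=CCBr
Why: Weiler-type acetoacetate dianion alkylation: the first equivalent of prenyl bromide alkylates the more basic γ-carbon of dianion 14, and the second equivalent alkylates the remaining lithium enolate 15 at the α-carbon in the same pot, giving ring carbons C-5 to C-8 with both prenyl groups (the α-centre is racemic and disappears on aromatisation).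

Step 7
Reactants: 16 methyl 7-methyl-2-(3-methylbut-2-en-1-yl)-3-oxooct-6-enoate (2.2 equiv); 12 (6S)-lactone
Product: 18 methyl (6E,9S)-9-[2,4-bis(methoxymethoxy)-3-(3-methylbut-2-en-1-yl)phenyl]-9-hydroxy-7-methoxy-2,4-bis(3-methylbut-2-en-1-yl)-3,5-dioxonon-6-enoate (C-2/C-4 epimer mixture), via dianion 17 (not isolated)
Conditions: 16, LiN(iPr)2 (2.05 equiv per 16), THF, −78 to 0 °C; 12, −78 to −30 °C; AcOH, −78 °C
Reagents that add atoms: none
Why: Huckin–Weiler-type Claisen acylation in which the γ-carbanion of the dianion adds 1,2 to the lactone carbonyl (the β-carbon is blocked by OMe and an alkyl group) and the tetrahedral intermediate opens because the new β-diketone is deprotonated at once (hence the second equivalent of dianion), leaving the benzylic C–O stereocentre untouched.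

Step 8
Reactants: 18 acyclic hydroxy enone keto ester
Product: 20 (2S)-2-[2,4-bis(methoxymethoxy)-3-(3-methylbut-2-en-1-yl)phenyl]-5,7-dihydroxy-6,8-bis(3-methylbut-2-en-1-yl)-2,3-dihydro-4H-chromen-4-one, via dihydropyranone 19 (not isolated)
Conditions: PPTS (0.2 equiv), THF–H2O (10:1), rt; then DBU (3 equiv), rt to 40 °C; pH 4 buffer
Reagents that add atoms: water, O
Why: Proposed new method: mild acid lets the C-9 hydroxyl add to the C-5 carbonyl of the vinylogous ester, water is lost to a methoxy-stabilised pyranyl oxocarbenium ion that is hydrolysed to dihydropyranone 19 (ring C; a Stork–Danheiser-type 1,3-carbonyl transposition with an internal O-nucleophile, so the C–O bond at the stereocentre is never broken and S is retained), and DBU then removes the doubly activated γ-CH so that the pyranone α-carbon attacks the methyl ester (intramolecular Claisen acylation; closest known types are the Harris-type cyclisation of 3,5,7-triketo esters to acylphloroglucinols and the base-mediated aromatisation of diketo-dioxinones to resorcylates), loss of methanol and enolisation giving the aromatic ring A.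

Step 9
Reactants: 20 bis-MOM flavanone
Product: 21 (2S)-2-[2,4-dihydroxy-3-(3-methylbut-2-en-1-yl)phenyl]-5,7-dihydroxy-6,8-bis(3-methylbut-2-en-1-yl)-2,3-dihydro-4H-chromen-4-one (CNP0129172.1)
Conditions: 3 M aq. HCl, MeOH, 45 °C, short reaction time
Reagents that add atoms: none
Why: Acid-catalysed acetal exchange cleaves both aryl MOM ethers; ring C is not opened under acid and a short reaction time at mild temperature keeps the ortho-prenyl phenols from cyclising to chromans, so C-2 stays (S).

**Compound list**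

1 | resorcinol (benzene-1,3-diol) | Oc1cccc(O)c1 | starting material
2 | 1,3-bis(methoxymethoxy)benzene | COCOc1cccc(OCOC)c1 | intermediate
3 | prenyl bromide (1-bromo-3-methylbut-2-ene) | CC(C)=CCBr | starting material
4 | [2,6-bis(methoxymethoxy)phenyl]lithium (not isolated) | [Li]c1c(OCOC)cccc1OCOC | intermediate
5 | 1,3-bis(methoxymethoxy)-2-(3-methylbut-2-en-1-yl)benzene | COCOc1cccc(OCOC)c1CC=C(C)C | intermediate
6 | [2,4-bis(methoxymethoxy)-3-(3-methylbut-2-en-1-yl)phenyl]lithium (not isolated) | [Li]c1ccc(OCOC)c(CC=C(C)C)c1OCOC | intermediate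
7 | 2,4-bis(methoxymethoxy)-3-(3-methylbut-2-en-1-yl)benzaldehyde | O=Cc1ccc(OCOC)c(CC=C(C)C)c1OCOC | intermediate
8 | methyl (2E)-3-methoxybut-2-enoate | CO/C(C)=C/C(=O)OC | starting material
9 | lithium (1Z)-1,3-dimethoxybuta-1,3-dien-1-olate (OLi trans to C-3, same geometry as in 10; not isolated) | C=C(OC)/C=C(\OC)O[Li] | intermediate
10 | (1E)-1,3-dimethoxy-1-(trimethylsilyloxy)buta-1,3-diene (Brassard's diene) | C=C(OC)/C=C(\OC)O[Si](C)(C)C | intermediate
11 | methyl (2E,5S)-5-[2,4-bis(methoxymethoxy)-3-(3-methylbut-2-en-1-yl)phenyl]-3-methoxy-5-(trimethylsilyloxy)pent-2-enoate (not isolated) | COC(=O)/C=C(OC)\C[C@H](O[Si](C)(C)C)c1ccc(OCOC)c(CC=C(C)C)c1OCOC | intermediate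
12 | (6S)-6-[2,4-bis(methoxymethoxy)-3-(3-methylbut-2-en-1-yl)phenyl]-4-methoxy-5,6-dihydro-2H-pyran-2-one | COC1=CC(=O)O[C@@H](C1)c1ccc(OCOC)c(CC=C(C)C)c1OCOC | intermediate
13 | methyl acetoacetate | COC(=O)CC(C)=O | starting material
14 | dilithium dianion of methyl acetoacetate (not isolated) | C=C(O[Li])C=C(OC)O[Li] | intermediate
15 | lithium enolate of methyl 7-methyl-3-oxooct-6-enoate (not isolated) | COC(=O)C=C(CCC=C(C)C)O[Li] | intermediate
16 | methyl 7-methyl-2-(3-methylbut-2-en-1-yl)-3-oxooct-6-enoate (racemic) | COC(=O)C(CC=C(C)C)C(=O)CCC=C(C)C | intermediate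
17 | dilithium dianion of 16 (not isolated) | COC(O[Li])=C(CC=C(C)C)C(O[Li])=CCC=C(C)C | intermediate
18 | methyl (6E,9S)-9-[2,4-bis(methoxymethoxy)-3-(3-methylbut-2-en-1-yl)phenyl]-9-hydroxy-7-methoxy-2,4-bis(3-methylbut-2-en-1-yl)-3,5-dioxonon-6-enoate | COC(=O)C(CC=C(C)C)C(=O)C(CC=C(C)C)C(=O)/C=C(OC)\C[C@H](O)c1ccc(OCOC)c(CC=C(C)C)c1OCOC | intermediate
19 | methyl 4-{(2S)-2-[2,4-bis(methoxymethoxy)-3-(3-methylbut-2-en-1-yl)phenyl]-4-oxo-3,4-dihydro-2H-pyran-6-yl}-7-methyl-2-(3-methylbut-2-en-1-yl)-3-oxooct-6-enoate (not isolated) | COC(=O)C(CC=C(C)C)C(=O)C(CC=C(C)C)C1=CC(=O)C[C@H](O1)c1ccc(OCOC)c(CC=C(C)C)c1OCOC | intermediate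
20 | (2S)-2-[2,4-bis(methoxymethoxy)-3-(3-methylbut-2-en-1-yl)phenyl]-5,7-dihydroxy-6,8-bis(3-methylbut-2-en-1-yl)-2,3-dihydro-4H-chromen-4-one | CC(C)=CCc1c(OCOC)ccc([C@@H]2CC(=O)c3c(O)c(CC=C(C)C)c(O)c(CC=C(C)C)c3O2)c1OCOC | intermediate
21 | (2S)-2-[2,4-dihydroxy-3-(3-methylbut-2-en-1-yl)phenyl]-5,7-dihydroxy-6,8-bis(3-methylbut-2-en-1-yl)-2,3-dihydro-4H-chromen-4-one | CC(C)=CCc1c(O)ccc([C@@H]2CC(=O)c3c(O)c(CC=C(C)C)c(O)c(CC=C(C)C)c3O2)c1O | target

**Step count and risks**

Total step count: 9. Longest linear sequence: 7 (steps 1, 2, 3, 5, 7, 8, 9 from resorcinol).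

Most likely to fail, in order of risk:

Step 7. The dianion may act as a base on 12 (γ-deprotonation and E1cB opening to an achiral dienoate), or the vinylogous lactone carbonyl may be too deactivated. The fallback sets out from 12 and comes back at 18. Lactone 12 is opened with Me(MeO)NH·HCl/AlMe3 in CH2Cl2 to the Weinreb amide (2E,5S)-5-[2,4-bis(methoxymethoxy)-3-(3-methylbut-2-en-1-yl)phenyl]-5-hydroxy-N,3-dimethoxy-N-methylpent-2-enamide F1. TBSCl/imidazole converts it into its tert-butyldimethylsilyl ether F2. Dianion 17 is then acylated by this acyclic amide (Weinreb ketone synthesis, no carboxylate leaving group that could trigger elimination) to give the tert-butyldimethylsilyl ether of 18 F3, and HF·pyridine in THF returns 18.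

Step 8. In the acid stage the electron-rich benzylic alcohol may ionise or dehydrate, or a γ-pyrone may form; in the base stage DBU may open ring C (retro-oxa-Michael, loss of ee) or the Claisen closure may be slow. The fallback sets out from 12 and comes back at 20, and replaces the base-mediated ring A closure by a neutral, thermal one. tert-Butyl acetoacetate is taken through the step 6 protocol to tert-butyl 7-methyl-2-(3-methylbut-2-en-1-yl)-3-oxooct-6-enoate F4, whose dianion opens 12 as in step 7 to the tert-butyl ester analogue of 18 F5. PPTS in wet THF gives the tert-butyl ester analogue of 19 F6, which is isolated and heated in toluene at 110 °C. Loss of tert-butanol gives an acylketene that is captured by the nucleophilic α-carbon of the vinylogous ester, and enolisation gives 20 without any base.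

Step 5. The aldehyde is electron-rich and carries a chelating ortho-OMOM group, so rate and ee may be low, and the sense of induction rests on analogy. The fallback sets out from 7 and comes back at 12, through an open-chain aldol and a separate lactonisation. Aldehyde 7 undergoes an enantioselective vinylogous Mukaiyama aldol addition with commercial 1-methoxy-1,3-bis(trimethylsilyloxy)buta-1,3-diene (Chan's diene) under Ti(OiPr)4/(S)-BINOL, with dilute acid work-up, to give methyl (5S)-5-[2,4-bis(methoxymethoxy)-3-(3-methylbut-2-en-1-yl)phenyl]-5-hydroxy-3-oxopentanoate F7. K2CO3 in MeOH followed by careful acidification lactonises it to (6S)-6-[2,4-bis(methoxymethoxy)-3-(3-methylbut-2-en-1-yl)phenyl]dihydro-2H-pyran-2,4(3H)-dione F8, which can be recrystallised to raise the ee. O-Methylation of its enol with Me2SO4/K2CO3 in acetone gives 12.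

**Further compounds**

F1 | step 7 | (2E,5S)-5-[2,4-bis(methoxymethoxy)-3-(3-methylbut-2-en-1-yl)phenyl]-5-hydroxy-N,3-dimethoxy-N-methylpent-2-enamide | CON(C)C(=O)/C=C(OC)\C[C@H](O)c1ccc(OCOC)c(CC=C(C)C)c1OCOC
F2 | step 7 | tert-butyldimethylsilyl ether of F1 | CON(C)C(=O)/C=C(OC)\C[C@H](O[Si](C)(C)C(C)(C)C)c1ccc(OCOC)c(CC=C(C)C)c1OCOC
F3 | step 7 | tert-butyldimethylsilyl ether of 18 | COC(=O)C(CC=C(C)C)C(=O)C(CC=C(C)C)C(=O)/C=C(OC)\C[C@H](O[Si](C)(C)C(C)(C)C)c1ccc(OCOC)c(CC=C(C)C)c1OCOC
F4 | step 8 | tert-butyl 7-methyl-2-(3-methylbut-2-en-1-yl)-3-oxooct-6-enoate | CC(C)=CCCC(=O)C(CC=C(C)C)C(=O)OC(C)(C)C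
F5 | step 8 | tert-butyl ester analogue of 18 | CC(C)(C)OC(=O)C(CC=C(C)C)C(=O)C(CC=C(C)C)C(=O)/C=C(OC)\C[C@H](O)c1ccc(OCOC)c(CC=C(C)C)c1OCOC
F6 | step 8 | tert-butyl ester analogue of 19 | CC(C)(C)OC(=O)C(CC=C(C)C)C(=O)C(CC=C(C)C)C1=CC(=O)C[C@H](O1)c1ccc(OCOC)c(CC=C(C)C)c1OCOC
F7 | step 5 | methyl (5S)-5-[2,4-bis(methoxymethoxy)-3-(3-methylbut-2-en-1-yl)phenyl]-5-hydroxy-3-oxopentanoate | COC(=O)CC(=O)C[C@H](O)c1ccc(OCOC)c(CC=C(C)C)c1OCOC
F8 | step 5 | (6S)-6-[2,4-bis(methoxymethoxy)-3-(3-methylbut-2-en-1-yl)phenyl]dihydro-2H-pyran-2,4(3H)-dione | O=C1CC(=O)O[C@@H](C1)c1ccc(OCOC)c(CC=C(C)C)c1OCOC
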